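The bond on which everything rests joins the diarylmethane CH2 to C5 of the isocoumarin. That CH2 sits para to the phenolic OH and ortho to the OMe of the benzyl ring, so this ring is a latent para-quinone methide. C5 of the isocoumarin is ortho to the C6 hydroxyl and para to the C8 methoxyl, the most nucleophilic carbon of its benzo ring. Mimicking the likely biogenesis, fluoride unmasks a 4-silyloxybenzyl acetate to the quinone methide, which the phenoxide of 6-hydroxy-8-methoxy-3-methylisocoumarin captures through C5. This gives the unprotected target in one operation. Each partner is made in four steps from a simple arene.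

Key step: step 9

Remark: the target has no stereocentre or other stereogenic element, so it is achiral and the route needs no stereocontrol; compounds 1 and 9 are taken as commercially available.

Step 1
Reactants: 1 3-bromo-5-methoxyphenol
Product: 2 (3-bromo-5-methoxyphenoxy)tri(propan-2-yl)silane
Conditions: TIPSCl, imidazole, DMF, rt
Reagents that add atoms: chlorotri(propan-2-yl)silane (TIPSCl), CC(C)[Si](Cl)(C(C)C)C(C)C
Why: Imidazole-promoted O-silylation of the only acidic OH; the bulky TIPS ether later shields both of its ortho positions in step 3 and is the fluoride-labile trigger of step 9.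

Step 2
Reactants: 2 (3-bromo-5-methoxyphenoxy)tri(propan-2-yl)silane
Product: 4 [3-methoxy-5-(methoxymethyl)phenoxy]tri(propan-2-yl)silane, via aryllithium 3 (not isolated)
Conditions: n-BuLi, THF, −78 °C; then MOMCl, −78 °C → 0 °C
Reagents that add atoms: chloromethyl methyl ether (MOMCl), COCCl
Why: Bromine–lithium exchange at −78 °C is much faster than any deprotonation, and the aryllithium should be alkylated at carbon by the highly reactive α-chloro ether (SN2) to give the benzylic methyl ether.

Step 3
Reactants: 4 [3-methoxy-5-(methoxymethyl)phenoxy]tri(propan-2-yl)silane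
Product: 6 2-methoxy-6-(methoxymethyl)-4-{[tri(propan-2-yl)silyl]oxy}benzaldehyde, via ortho-lithiated arene 5 (not isolated)
Conditions: n-BuLi, Et2O, 0 °C → rt; then DMF, −78 °C → rt; aq. NH4Cl
Reagents that add atoms: N,N-dimethylformamide (DMF), CN(C)C=O
Why: Directed ortho-metalation should occur at the ring carbon between OMe and CH2OMe, the only position flanked by two coordinating groups and not shielded by the bulky silyloxy group, with the weakly coordinating solvent favouring ring over benzylic deprotonation, and DMF then formylates the aryllithium (Bouveault-type formylation).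

Step 4
Reactants: 6 2-methoxy-6-(methoxymethyl)-4-{[tri(propan-2-yl)silyl]oxy}benzaldehyde
Product: 8 [2-methoxy-6-(methoxymethyl)-4-{[tri(propan-2-yl)silyl]oxy}phenyl]methyl acetate, via benzylic alcohol 7 (not isolated)
Conditions: NaBH4, MeOH/THF, 0 °C; concentrate; then Ac2O, pyridine, DMAP (cat.), CH2Cl2, 0 °C → rt; chromatography on Et3N-deactivated silica
Reagents that add atoms: acetic anhydride, CC(=O)OC(C)=O
Why: Chemoselective NaBH4 reduction of the aldehyde followed by DMAP-catalysed O-acetylation installs the benzylic leaving group under conditions that leave the aryl silyl ether and the methyl ethers untouched.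

Step 5
Reactants: 9 methyl 2,4-dihydroxy-6-methylbenzoate (methyl orsellinate)
Product: 10 methyl 2-hydroxy-4-(methoxymethoxy)-6-methylbenzoate
Conditions: MOMCl (1.05 equiv), i-Pr2NEt, CH2Cl2, 0 °C
Reagents that add atoms: chloromethyl methyl ether (MOMCl), COCCl
Why: The 2-OH is locked in a hydrogen bond to the ester carbonyl, so Williamson-type alkylation with one equivalent of MOMCl should occur selectively at the free 4-OH.

Step 6
Reactants: 10 methyl 2-hydroxy-4-(methoxymethoxy)-6-methylbenzoate
Product: 11 methyl 2-methoxy-4-(methoxymethoxy)-6-methylbenzoate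
Conditions: MeI, K2CO3, DMF, 50 °C
Reagents that add atoms: iodomethane, CI
Why: Williamson O-methylation of the remaining chelated phenol under mildly forcing conditions, to which the MOM acetal and the ester are stable.

Step 7
Reactants: 11 methyl 2-methoxy-4-(methoxymethoxy)-6-methylbenzoate
Product: 13 methyl 2-methoxy-4-(methoxymethoxy)-6-(2-oxopropyl)benzoate, via lithiated toluate 12 (not isolated)
Conditions: LDA (2.2 equiv), THF, −78 °C; then MeC(O)N(OMe)Me, −78 °C → 0 °C; aq. NH4Cl
Reagents that add atoms: N-methoxy-N-methylacetamide, CC(=O)N(C)OC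
Why: Lateral (benzylic) lithiation of the ortho-toluate gives a stabilised dienolate that does not attack the doubly ortho-substituted ester at −78 °C and is C-acylated by the Weinreb amide, whose chelated adduct prevents over-addition (the second equivalent of LDA is consumed by the more acidic product).

Step 8
Reactants: 13 methyl 2-methoxy-4-(methoxymethoxy)-6-(2-oxopropyl)benzoate
Product: 15 6-hydroxy-8-methoxy-3-methyl-1H-isochromen-1-one, via phenolic keto ester 14 (not isolated)
Conditions: 3 M HCl in MeOH, 50 °C; evaporate; then p-TsOH·H2O (0.2 equiv), toluene, reflux with distillative removal of MeOH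
Reagents that add atoms: none
Why: Acidic methanol cleaves the MOM acetal with the formaldehyde unit trapped as dimethoxymethane, and acid-catalysed enol lactonisation of the ketone onto the neighbouring ester, driven by removal of methanol, should close the conjugated pyranone ring.

Step 9
Reactants: 8 [2-methoxy-6-(methoxymethyl)-4-{[tri(propan-2-yl)silyl]oxy}phenyl]methyl acetate; 15 6-hydroxy-8-methoxy-3-methyl-1H-isochromen-1-one (2.5 equiv, excess recovered)
Product: 18 6-hydroxy-5-{[4-hydroxy-2-methoxy-6-(methoxymethyl)phenyl]methyl}-8-methoxy-3-methyl-1H-isochromen-1-one, via cesium phenolate 16 (not isolated), via para-quinone methide 17 (not isolated)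
Conditions: CsF (4 equiv), DMF, 0 °C → rt, slow addition of 8 to 15/CsF; then 40 °C; aq. NH4Cl
Reagents that add atoms: none
Why: Fluoride cleaves the Si–O bond of 8, and the cesium phenolate 16 expels acetate from the para benzylic carbon in a 1,6-elimination to give para-quinone methide 17, whose exocyclic CH2 is attacked by C5 of the phenolate of 15 (1,6-conjugate addition), after which tautomerisation restores both arenes. The closest known reaction types are the fluoride-triggered generation of quinone methides from silyloxybenzyl esters and the ortho C-alkylation of phenols and naphthols by para-quinone methides, the elementary step of base-catalysed phenol–formaldehyde condensation. No ring is closed and no stereocentre is formed. The step needs attack through C5 and not through O6, C7 or the donor ring: the 6-OH of 15, para to the lactone-bearing C8a, is a vinylogous acid and the only phenol acidic enough to be ionised by fluoride, and in its phenolate C5 is ortho to O6 and para to the C8 methoxyl, whereas C7 lies between two oxygen substituents. O-Alkylation would give an aryl 4-hydroxybenzyl ether that re-forms 17 under the conditions, so the irreversible C–C bond formation should drain this equilibrium on warming. Slow addition of 8 to an excess of 15 keeps the concentration of 17 low and should suppress its oligomerisation and a second alkylation.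

Compound list
1 | 3-bromo-5-methoxyphenol | COc1cc(O)cc(Br)c1 | starting material
2 | (3-bromo-5-methoxyphenoxy)tri(propan-2-yl)silane | COc1cc(Br)cc(O[Si](C(C)C)(C(C)C)C(C)C)c1 | intermediate
3 | [3-methoxy-5-{[tri(propan-2-yl)silyl]oxy}phenyl]lithium | [Li]c1cc(OC)cc(O[Si](C(C)C)(C(C)C)C(C)C)c1 | intermediate
4 | [3-methoxy-5-(methoxymethyl)phenoxy]tri(propan-2-yl)silane | COCc1cc(OC)cc(O[Si](C(C)C)(C(C)C)C(C)C)c1 | intermediate
5 | [2-methoxy-6-(methoxymethyl)-4-{[tri(propan-2-yl)silyl]oxy}phenyl]lithium | [Li]c1c(OC)cc(O[Si](C(C)C)(C(C)C)C(C)C)cc1COC | intermediate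
6 | 2-methoxy-6-(methoxymethyl)-4-{[tri(propan-2-yl)silyl]oxy}benzaldehyde | COCc1cc(O[Si](C(C)C)(C(C)C)C(C)C)cc(OC)c1C=O | intermediate
7 | [2-methoxy-6-(methoxymethyl)-4-{[tri(propan-2-yl)silyl]oxy}phenyl]methanol | COCc1cc(O[Si](C(C)C)(C(C)C)C(C)C)cc(OC)c1CO | intermediate
8 | [2-methoxy-6-(methoxymethyl)-4-{[tri(propan-2-yl)silyl]oxy}phenyl]methyl acetate | COCc1cc(O[Si](C(C)C)(C(C)C)C(C)C)cc(OC)c1COC(C)=O | intermediate
9 | methyl 2,4-dihydroxy-6-methylbenzoate (methyl orsellinate) | COC(=O)c1c(C)cc(O)cc1O | starting material
10 | methyl 2-hydroxy-4-(methoxymethoxy)-6-methylbenzoate | COCOc1cc(C)c(C(=O)OC)c(O)c1 | intermediate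
11 | methyl 2-methoxy-4-(methoxymethoxy)-6-methylbenzoate | COCOc1cc(C)c(C(=O)OC)c(OC)c1 | intermediate
12 | methyl 2-(lithiomethyl)-6-methoxy-4-(methoxymethoxy)benzoate | [Li]Cc1cc(OCOC)cc(OC)c1C(=O)OC | intermediate
13 | methyl 2-methoxy-4-(methoxymethoxy)-6-(2-oxopropyl)benzoate | COCOc1cc(CC(C)=O)c(C(=O)OC)c(OC)c1 | intermediate
14 | methyl 4-hydroxy-2-methoxy-6-(2-oxopropyl)benzoate | COC(=O)c1c(CC(C)=O)cc(O)cc1OC | intermediate
15 | 6-hydroxy-8-methoxy-3-methyl-1H-isochromen-1-one | COc1cc(O)cc2cc(C)oc(=O)c12 | intermediate
16 | cesium 4-(acetoxymethyl)-3-methoxy-5-(methoxymethyl)phenolate | [Cs+].[O-]c1cc(COC)c(COC(C)=O)c(OC)c1 | intermediate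
17 | 3-methoxy-5-(methoxymethyl)-4-methylidenecyclohexa-2,5-dien-1-one | C=C1C(COC)=CC(=O)C=C1OC | intermediate
18 | 6-hydroxy-5-{[4-hydroxy-2-methoxy-6-(methoxymethyl)phenyl]methyl}-8-methoxy-3-methyl-1H-isochromen-1-one | COCc1cc(O)cc(OC)c1Cc1c(O)cc(OC)c2c(=O)oc(C)cc12 | target

Total step count: 9. Longest linear sequence: 5 steps (steps 1–4 then 9, or steps 5–8 then 9).

Steps most likely to fail

Step 9. The quinone methide may be consumed by oligomerisation, by persistent O-alkylation or by attack of C7 faster than by C5. The fallback fixes the position through a halide and forms the same bond by sp2–sp3 Suzuki–Miyaura coupling. Setting out from 15, bromination with NBS in MeCN at 0 °C should give 5-bromo-6-hydroxy-8-methoxy-3-methyl-1H-isochromen-1-one F1, whose regiochemistry can be secured and any isomer removed before the coupling. In parallel the ortho-lithiated arene 5, generated from 4 as in step 3, is quenched with 2-(chloromethyl)-4,4,5,5-tetramethyl-1,3,2-dioxaborolane (Matteson homologation) to give 2-{[2-methoxy-6-(methoxymethyl)-4-{[tri(propan-2-yl)silyl]oxy}phenyl]methyl}-4,4,5,5-tetramethyl-1,3,2-dioxaborolane F2. Coupling of F1 with F2 (Pd(OAc)2, SPhos, K3PO4, toluene/H2O, 80 °C) should give 6-hydroxy-8-methoxy-5-{[2-methoxy-6-(methoxymethyl)-4-{[tri(propan-2-yl)silyl]oxy}phenyl]methyl}-3-methyl-1H-isochromen-1-one F3. Desilylation with TBAF in THF at 0 °C comes back to the route at 18.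

Step 3. Deprotonation may occur at the benzylic CH2OMe carbon, followed by Wittig rearrangement, or ring metalation may remain incomplete. The fallback sets out from 2 and lets C–H acidity choose the site. LDA in THF at −78 °C should deprotonate the ring carbon between Br and OMe, the most acidic and the only unshielded position, and a DMF quench should give 2-bromo-6-methoxy-4-{[tri(propan-2-yl)silyl]oxy}benzaldehyde F4. Suzuki–Miyaura coupling of F4 with potassium (methoxymethyl)trifluoroborate (Pd(OAc)2, RuPhos, Cs2CO3, dioxane/H2O, 100 °C) then introduces the CH2OMe group and comes back to the route at 6, bypassing steps 2 and 3.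

Step 8. Enol lactonisation of the hindered methyl ester may stay incomplete, or the formaldehyde unit released from the MOM group may condense with the electron-rich phenol. The fallback sets out from 13 and closes the ring by cyclodehydration of a keto acid. Dealkylative cleavage of the methyl ester (LiI, pyridine, reflux, then acidification) should give 2-methoxy-4-(methoxymethoxy)-6-(2-oxopropyl)benzoic acid F5. Heating F5 in Ac2O at 100 °C should give 8-methoxy-6-(methoxymethoxy)-3-methyl-1H-isochromen-1-one F6. Brief treatment of F6 with HCl in MeOH at rt removes the MOM group and comes back to the route at 15.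

Further compounds
F1 | step 9 | 5-bromo-6-hydroxy-8-methoxy-3-methyl-1H-isochromen-1-one | COc1cc(O)c(Br)c2cc(C)oc(=O)c12
F2 | step 9 | 2-{[2-methoxy-6-(methoxymethyl)-4-{[tri(propan-2-yl)silyl]oxy}phenyl]methyl}-4,4,5,5-tetramethyl-1,3,2-dioxaborolane | COCc1cc(O[Si](C(C)C)(C(C)C)C(C)C)cc(OC)c1CB1OC(C)(C)C(C)(C)O1
F3 | step 9 | 6-hydroxy-8-methoxy-5-{[2-methoxy-6-(methoxymethyl)-4-{[tri(propan-2-yl)silyl]oxy}phenyl]methyl}-3-methyl-1H-isochromen-1-one | COCc1cc(O[Si](C(C)C)(C(C)C)C(C)C)cc(OC)c1Cc1c(O)cc(OC)c2c(=O)oc(C)cc12
F4 | step 3 | 2-bromo-6-methoxy-4-{[tri(propan-2-yl)silyl]oxy}benzaldehyde | COc1cc(O[Si](C(C)C)(C(C)C)C(C)C)cc(Br)c1C=O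
F5 | step 8 | 2-methoxy-4-(methoxymethoxy)-6-(2-oxopropyl)benzoic acid | COCOc1cc(CC(C)=O)c(C(=O)O)c(OC)c1
F6 | step 8 | 8-methoxy-6-(methoxymethoxy)-3-methyl-1H-isochromen-1-one | COCOc1cc(OC)c2c(=O)oc(C)cc2c1
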